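**Retrosynthetic overview**
1. The plan rests on ring A of the flavone (C4a, C5, C6, C7, C8, C8a). Oxygen at C5 and C8 stand para to each other with C6–CH3 and C7–O between them, which is the pattern of a hydroquinone monoether grown from a squaric ester.
2. C7–OH is unmasked last from its isopropyl ether. Ring A is then cut at C4a–C5 (4π opening/6π closure) back to a 4-methoxy-4-(4-pyranon-6-yl)cyclobutenone.
3. The C8–C8a bond comes from 1,2-addition of C6-lithiated 3-methoxy-2-(4-methoxyphenyl)-4-pyranone to 3-isopropoxy-4-methylcyclobutenedione (diisopropyl squarate + MeLi). O-methylation of the carbinol then sets the future C8–OMe.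
4. Ring C is bought as pyromeconic acid. C2-bromination, O-methylation and Suzuki coupling attach ring B.
5. Ring order: C (purchased), B attached, four-membered ring added, ring A closed last.

Key step: step 7

Remark: the target has no stereocentre, so the call for a single enantiomer is met trivially; the only centres on the way (the quaternary cyclobutenone carbon and C4a of the transient dienone) are racemic and vanish in the key step. Pyranone atoms are numbered throughout as O1, C2 (aryl), C3 (OMe), C4 (C=O), C5–H, C6–H.

**Step 1**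
Reactants: 1 3-hydroxy-4H-pyran-4-one (pyromeconic acid)
Product: 2 2-bromo-3-hydroxy-4H-pyran-4-one
Conditions: NBS (1.0 equiv), MeCN, 0 °C to rt, dark
Reagents that add atoms: N-bromosuccinimide, O=C1CCC(=O)N1Br
Why: Electrophilic bromination of an enol: the 3-OH makes C2 the nucleophilic β-carbon of the enol, the site at which 3-hydroxy-4-pyranones (kojic acid, pyromeconic acid) take up halogen, Mannich and aldol electrophiles, whereas C5 and C6 belong to the deactivated vinylogous ester half of the ring.

**Step 2**
Reactants: 2 2-bromo-3-hydroxy-4H-pyran-4-one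
Product: 3 2-bromo-3-methoxy-4H-pyran-4-one
Conditions: MeI (3 equiv), K2CO3, DMF, rt
Reagents that add atoms: iodomethane, CI
Why: Williamson O-methylation of the acidic enolic OH is the usual route to 3-methoxy-4-pyranones; the weak base, room temperature and excess MeI keep addition–elimination at the C2–Br bond from competing.

**Step 3**
Reactants: 3 2-bromo-3-methoxy-4H-pyran-4-one; 4 4-methoxyphenylboronic acid
Product: 5 3-methoxy-2-(4-methoxyphenyl)-4H-pyran-4-one
Conditions: Pd(dppf)Cl2 (3 mol %), K3PO4, 1,4-dioxane/H2O (10:1), 80 °C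
Reagents that add atoms: none
Why: Suzuki–Miyaura coupling: the C2–Br bond is a vinylogous acyl bromide that should add to Pd(0) readily, and phosphate base in a solvent poor in water limits hydrolytic loss of bromide.

**Step 4**
Reactants: 6 diisopropyl squarate (3,4-diisopropoxycyclobut-3-ene-1,2-dione)
Product: 8 3-isopropoxy-4-methylcyclobut-3-ene-1,2-dione, via methyllithium adduct 7 (not isolated)
Conditions: MeLi (1.05 equiv), THF, −78 °C; aq NH4Cl; crude adduct, conc. HCl (cat.), CH2Cl2, rt
Reagents that add atoms: methyllithium, [Li]C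
Why: 1,2-Addition of an organolithium to one carbonyl of a dialkyl squarate, followed by acid-catalysed 1,3-transposition of the carbinol oxygen with loss of isopropanol, is the standard entry to 3-alkoxy-4-alkylcyclobutenediones; the carbinol centre of 7 is racemic and disappears.

**Step 5**
Reactants: 5 3-methoxy-2-(4-methoxyphenyl)-4H-pyran-4-one; 8 3-isopropoxy-4-methylcyclobut-3-ene-1,2-dione
Product: 10 4-hydroxy-3-isopropoxy-4-[5-methoxy-6-(4-methoxyphenyl)-4-oxo-4H-pyran-2-yl]-2-methylcyclobut-2-en-1-one (racemic), via 6-lithiopyranone 9 (not isolated)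
Conditions: LiTMP (from TMPH and n-BuLi, 1.1 equiv), THF, −78 °C, 30 min; cannulated into 8 (1.2 equiv), THF, −78 °C; aq NH4Cl, −78 °C
Reagents that add atoms: none
Why: Deprotonative lithiation with a hindered, non-nucleophilic amide should take C6–H next to the ring oxygen, the most acidic ring C–H of a γ-pyrone (the counterpart of chromone 2-lithiation), and the organolithium then adds 1,2 to the carbonyl of 8 that is flanked by C–OiPr, because the other carbonyl is deactivated as a vinylogous ester; the new quaternary centre forms racemic and is erased in step 7.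

**Step 6**
Reactants: 10 4-hydroxy-3-isopropoxy-4-[5-methoxy-6-(4-methoxyphenyl)-4-oxo-4H-pyran-2-yl]-2-methylcyclobut-2-en-1-one
Product: 11 3-isopropoxy-4-methoxy-4-[5-methoxy-6-(4-methoxyphenyl)-4-oxo-4H-pyran-2-yl]-2-methylcyclobut-2-en-1-one (racemic)
Conditions: MeI (10 equiv), Ag2O (2 equiv), 4 Å MS, 1,4-dioxane, rt, dark
Reagents that add atoms: iodomethane, CI
Why: Purdie methylation (MeI/Ag2O) etherifies the tertiary carbinol under nearly neutral conditions, which avoids alkoxide-induced opening of the strained ring, and it is preferred to MeOTf, which would also O-methylate the pyranone carbonyl to a 4-methoxypyrylium salt; the racemic centre is untouched.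

**Step 7**
Reactants: 11 3-isopropoxy-4-methoxy-4-[5-methoxy-6-(4-methoxyphenyl)-4-oxo-4H-pyran-2-yl]-2-methylcyclobut-2-en-1-one
Product: 14 5-hydroxy-7-isopropoxy-3,8-dimethoxy-2-(4-methoxyphenyl)-6-methyl-4H-chromen-4-one, via vinylketene 12 (not isolated), via 4aH-dienone 13 (not isolated)
Conditions: p-xylene (0.02 M, degassed), 138 °C, Ar
Reagents that add atoms: none
Why: Proposed new method: heating breaks the cyclobutenone C1–C4 bond in a conrotatory 4π electrocyclic opening in which the 4-methoxy donor rotates away from the ring, so the pyranonyl group ends up cis to the ketene in vinylketene 12. The electrophilic ketene carbon then bonds to pyranone C5, the nucleophilic β-carbon of the ring enol ether O1–C6=C5, in a disrotatory 6π electrocyclisation that forms C4a–C5 and closes the six-membered carbocycle (ring A) as dienone 13. The C4a–H of 13 sits between two carbonyl groups and should enolise at once to the C5 phenol, chelated to C4=O, so aromatisation drives the sequence. The closest known reaction is the Moore rearrangement of 4-aryl-, 4-alkenyl- and 4-heteroaryl-4-alkoxycyclobutenones to hydroquinone monoethers; a 4-pyranone C=C has not been shown as the 2π partner, but its small aromatic stabilisation and matched polarity should make it at least as willing as a benzene or furan ring. No stereocentre remains, since the quaternary carbon of 11 and C4a of 13 both become sp2. The step needs torquoselectivity, secured by the OMe donor (a ketene with OMe inward can only re-close to 11 and open again), and site selectivity, secured because C6 has a single carbon neighbour (C5, the other being O1), while the order C5–OH, C6–Me, C7–OiPr, C8–OMe is dictated by the connectivity of the four-membered ring.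

**Step 8**
Reactants: 14 5-hydroxy-7-isopropoxy-3,8-dimethoxy-2-(4-methoxyphenyl)-6-methyl-4H-chromen-4-one
Product: 15 5,7-dihydroxy-3,8-dimethoxy-2-(4-methoxyphenyl)-6-methyl-4H-chromen-4-one (target)
Conditions: BCl3 (1 M in CH2Cl2, 3 equiv), CH2Cl2, −78 to 0 °C; H2O
Reagents that add atoms: none
Why: Lewis acid ether cleavage: BCl3 removes a secondary isopropyl aryl ether through a carbocation-like C–O scission much faster than it attacks aryl methyl ethers at or below 0 °C, and the boron chelate formed at once between 5-O and C4=O keeps the carbonyl from assisting loss of the 3-O-methyl group.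

**Compound list**
1 | 3-hydroxy-4H-pyran-4-one (pyromeconic acid) | O=c1ccocc1O | starting material
2 | 2-bromo-3-hydroxy-4H-pyran-4-one | O=c1ccoc(Br)c1O | intermediate
3 | 2-bromo-3-methoxy-4H-pyran-4-one | COc1c(Br)occc1=O | intermediate
4 | 4-methoxyphenylboronic acid | COc1ccc(cc1)B(O)O | starting material
5 | 3-methoxy-2-(4-methoxyphenyl)-4H-pyran-4-one | COc1ccc(cc1)-c1occc(=O)c1OC | intermediate
6 | diisopropyl squarate | CC(C)OC1=C(OC(C)C)C(=O)C1=O | starting material
7 | 4-hydroxy-2,3-diisopropoxy-4-methylcyclobut-2-en-1-one (racemic, not isolated) | CC(C)OC1=C(OC(C)C)C(C)(O)C1=O | intermediate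
8 | 3-isopropoxy-4-methylcyclobut-3-ene-1,2-dione | CC(C)OC1=C(C)C(=O)C1=O | intermediate
9 | 6-lithio-3-methoxy-2-(4-methoxyphenyl)-4H-pyran-4-one (not isolated) | [Li]c1cc(=O)c(OC)c(-c2ccc(OC)cc2)o1 | intermediate
10 | 4-hydroxy-3-isopropoxy-4-[5-methoxy-6-(4-methoxyphenyl)-4-oxo-4H-pyran-2-yl]-2-methylcyclobut-2-en-1-one (racemic) | COc1ccc(cc1)-c1oc(cc(=O)c1OC)C1(O)C(=O)C(C)=C1OC(C)C | intermediate
11 | 3-isopropoxy-4-methoxy-4-[5-methoxy-6-(4-methoxyphenyl)-4-oxo-4H-pyran-2-yl]-2-methylcyclobut-2-en-1-one (racemic) | COc1ccc(cc1)-c1oc(cc(=O)c1OC)C1(OC)C(=O)C(C)=C1OC(C)C | intermediate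
12 | (3Z)-3-isopropoxy-4-methoxy-4-[5-methoxy-6-(4-methoxyphenyl)-4-oxo-4H-pyran-2-yl]-2-methylbuta-1,3-dien-1-one (vinylketene, not isolated) | O=C=C(C)/C(OC(C)C)=C(OC)\c1cc(=O)c(OC)c(-c2ccc(OC)cc2)o1 | intermediate
13 | 7-isopropoxy-3,8-dimethoxy-2-(4-methoxyphenyl)-6-methyl-4aH-chromene-4,5-dione (racemic, not isolated) | COc1ccc(cc1)C1=C(OC)C(=O)C2C(=O)C(C)=C(OC(C)C)C(OC)=C2O1 | intermediate
14 | 5-hydroxy-7-isopropoxy-3,8-dimethoxy-2-(4-methoxyphenyl)-6-methyl-4H-chromen-4-one | COc1ccc(cc1)-c1oc2c(OC)c(OC(C)C)c(C)c(O)c2c(=O)c1OC | intermediate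
15 | 5,7-dihydroxy-3,8-dimethoxy-2-(4-methoxyphenyl)-6-methyl-4H-chromen-4-one | COc1ccc(-c2oc3c(OC)c(O)c(C)c(O)c3c(=O)c2OC)cc1 | target

Total step count: 8. Longest linear sequence: 7 steps (1, 2, 3, 5, 6, 7, 8); step 4 is the side branch.

**Steps most likely to fail**

**Step 7 (bears the label).**
- What may go wrong: the 6π closure onto the pyranone C5=C6 bond may be slower than loss of the vinylketene. That loss can occur by dimerisation, capture by traces of water or thermal breakdown, because closure interrupts the cross-conjugated pyranone.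
- Fallback (known chemistry only), from 8 to 15: ring A is made alone by the established alkenyl version of the same ring expansion, and ring C is closed last.
- tert-Butyl vinyl ether is α-lithiated (t-BuLi, THF, −78 to 0 °C) to (1-tert-butoxyvinyl)lithium F1. This is added to 8 at −78 °C, and trapping of the alkoxide with MeOTf should give 4-(1-tert-butoxyvinyl)-3-isopropoxy-4-methoxy-2-methylcyclobut-2-en-1-one F2.
- Heating in toluene (110 °C) should give 5-tert-butoxy-3-isopropoxy-4-methoxy-2-methylphenol F3. MeI/K2CO3 should then give its methyl ether 1-tert-butoxy-3-isopropoxy-2,5-dimethoxy-4-methylbenzene F4.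
- TFA in CH2Cl2 removes only the tert-butyl group to give 3-isopropoxy-2,5-dimethoxy-4-methylphenol F5. Its single free OH is the future O1, so the 6-methyl/8-methoxy orientation stays fixed.
- A Hoesch acylation at the only free ring position (methoxyacetonitrile, ZnCl2, HCl, Et2O; then hot water) gives 1-(2-hydroxy-4-isopropoxy-3,6-dimethoxy-5-methylphenyl)-2-methoxyethan-1-one F6.
- An Allan–Robinson condensation (4-methoxybenzoic anhydride, sodium 4-methoxybenzoate, 175 °C; then KOH, EtOH) gives 7-isopropoxy-3,5,8-trimethoxy-2-(4-methoxyphenyl)-6-methyl-4H-chromen-4-one F7.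
- BCl3 (CH2Cl2, −78 to 0 °C) cleaves the carbonyl-chelated 5-O-methyl and the 7-O-isopropyl groups to give 15.

**Step 5.**
- What may go wrong: deprotonation at C5 instead of C6, followed by ring opening through β-elimination of the ring oxygen; addition of the lithiated pyranone to pyranone that is not yet metalated; proton transfer from the methyl group of 8.
- Fallback, from 5 to 10: deprotonation by a lithium amide is replaced by halogen–metal exchange on an isolated halide.
- 5 is zincated with TMPZnCl·LiCl (THF, 25 °C) to chloro[5-methoxy-6-(4-methoxyphenyl)-4-oxo-4H-pyran-2-yl]zinc F8, a species too covalent to ring-open or self-add.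
- Quenching with iodine gives 2-iodo-5-methoxy-6-(4-methoxyphenyl)-4H-pyran-4-one F9, which is isolated so that the site of metalation can be proven.
- Iodine–magnesium exchange (i-PrMgCl·LiCl, THF, −40 °C) gives chloro[5-methoxy-6-(4-methoxyphenyl)-4-oxo-4H-pyran-2-yl]magnesium F10. This is added to 8 at −40 °C and should give 10 after an NH4Cl quench.

**Step 6.**
- What may go wrong: sluggish etherification of the hindered tertiary carbinol, and ring opening or rearrangement of the hydroxycyclobutenone on long contact with basic silver oxide.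
- Fallback, from 10 to 14: the order of methylation and ring expansion is reversed.
- 10 is heated directly in degassed p-xylene under argon (a 4-OH also rotates outward). This should give the hydroquinone 5,8-dihydroxy-7-isopropoxy-3-methoxy-2-(4-methoxyphenyl)-6-methyl-4H-chromen-4-one F11.
- Its 5-OH is locked in the hydrogen bond to C4=O, so MeI (1 equiv), K2CO3, acetone under argon should methylate only the 8-OH and give 14.

**Further compounds**
F1 | step 7 | (1-tert-butoxyvinyl)lithium | [Li]C(=C)OC(C)(C)C
F2 | step 7 | 4-(1-tert-butoxyvinyl)-3-isopropoxy-4-methoxy-2-methylcyclobut-2-en-1-one (racemic) | C=C(OC(C)(C)C)C1(OC)C(=O)C(C)=C1OC(C)C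
F3 | step 7 | 5-tert-butoxy-3-isopropoxy-4-methoxy-2-methylphenol | Cc1c(O)cc(OC(C)(C)C)c(OC)c1OC(C)C
F4 | step 7 | 1-tert-butoxy-3-isopropoxy-2,5-dimethoxy-4-methylbenzene | Cc1c(OC)cc(OC(C)(C)C)c(OC)c1OC(C)C
F5 | step 7 | 3-isopropoxy-2,5-dimethoxy-4-methylphenol | Cc1c(OC)cc(O)c(OC)c1OC(C)C
F6 | step 7 | 1-(2-hydroxy-4-isopropoxy-3,6-dimethoxy-5-methylphenyl)-2-methoxyethan-1-one | COCC(=O)c1c(O)c(OC)c(OC(C)C)c(C)c1OC
F7 | step 7 | 7-isopropoxy-3,5,8-trimethoxy-2-(4-methoxyphenyl)-6-methyl-4H-chromen-4-one | COc1ccc(cc1)-c1oc2c(OC)c(OC(C)C)c(C)c(OC)c2c(=O)c1OC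
F8 | step 5 | chloro[5-methoxy-6-(4-methoxyphenyl)-4-oxo-4H-pyran-2-yl]zinc | Cl[Zn]c1cc(=O)c(OC)c(-c2ccc(OC)cc2)o1
F9 | step 5 | 2-iodo-5-methoxy-6-(4-methoxyphenyl)-4H-pyran-4-one | COc1ccc(cc1)-c1oc(I)cc(=O)c1OC
F10 | step 5 | chloro[5-methoxy-6-(4-methoxyphenyl)-4-oxo-4H-pyran-2-yl]magnesium | Cl[Mg]c1cc(=O)c(OC)c(-c2ccc(OC)cc2)o1
F11 | step 6 | 5,8-dihydroxy-7-isopropoxy-3-methoxy-2-(4-methoxyphenyl)-6-methyl-4H-chromen-4-one | COc1ccc(cc1)-c1oc2c(O)c(OC(C)C)c(C)c(O)c2c(=O)c1OC
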